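## Structural features

The target is a C25 terpenoid built on a trans-fused decalin (ring A: C1–C5 and C10; ring B: C5–C10; labdane numbering, C17 on C8, C18 and C19 on C4, C20 on C10, C16 on C13). From C9 a β-oriented chain C11–C12–C13(CH3)=C14–C15(OH) ends at C5′ of a 4-methylfuran-2(5H)-one (lactone atoms O1′, C2′ carbonyl, C3′, C4′ methyl-bearing, C5′). Ring B carries five stereocentres: C10 (S, quaternary, β-methyl), C5 (S, α-H), C6 (S, equatorial 6α-OH), C9 (R, equatorial chain) and C8 (R, tertiary 8α-OH with axial 8β-methyl). C5, C10 and C9 are contiguous, with C6 next to C5 and C8 next to C9. A second, isolated pair, C15 (S) and C5′ (S), forms a threo diol unit; four bonds of chain and an E trisubstituted alkene separate it from the ring, so the decalin cannot relay its configuration there. Fragile points are the butenolide (acidic C5′–H, so epimerisation or elimination to a γ-ylidene lactone under base), the allylic C15 carbinol (ionisation under acid) and the tertiary C8 alcohol. Any stage in which C8 is a ketone β to the C6 oxygen is open to retro-aldol cleavage or loss of water. The real difficulty is the crowded ring B between the C4 gem-dimethyl group and quaternary C10, together with the remote C15/C5′ pair. The key step exploits the fact that the C6 carbinol is β to C8 through C7 and that the groups on C5, C6 and C9 are all equatorial in the trans-decalin. With C8 as a methyl ketone and C6 as an aldehyde, the C6–C7 bond of ring B can therefore be closed reversibly and allowed to settle into the natural arrangement.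

## Logic of the disconnections

36 to 35: only O–Si bonds are cut. The hydroxyls on C6, C8 and C15 are carried as one kind of silyl ether so that a single mild step ends the synthesis. The forward step must avoid base (C5′–H) and strong acid (C15).

35 to 34 to 33: the C3′=C4′ bond (metathesis) and the C2′–O5′ ester bond are cut. The butenolide is too acidic at C5′ to survive organometallic chemistry, so it is made last from an allylic alcohol bearing an isopropenyl group. The ring closure must prefer the five-membered lactone on the 1,1-disubstituted alkene over any reaction at C13=C14, and only the C5′ oxygen may be free at the acylation, hence 33 from 32 from 31.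

31 to 22 and 28: the C14–C15 bond is cut. This separates the decalin from the C15/C5′ pair and lets C15 be set from the existing C5′ centre. The gain is convergence. The forward step needs retention of the E geometry, chelate control, and an aldehyde that is not epimerised.

28 back to 23 (through 27, 26, 25, 24): no skeletal bond is cut; the C5′ oxygen stereocentre is traced to an asymmetric epoxidation of an achiral allylic alcohol. The demand is regiocontrol in placing the benzyl-type ether on the secondary oxygen.

22 to 20 (and 20 to 19 to 18): the C13–CH3 and C14–I bonds are cut, leaving a terminal alkyne. The forward step must add methyl and metal syn with methyl on the internal carbon. The protecting-group changes 18 to 20 remove acidic protons.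

18 to 14 (through 17, 16, 15): the C8–C17 bond and the tertiary C8–O relationship are traced to a C8 ketone. Direct methyl addition would attack from the equatorial side and give the wrong epimer, so the carbon comes in as a methylene and the oxygen is then delivered from the α face. The demand is face selectivity at an exocyclic alkene next to the axial C10 methyl.

14 to 13: the C6–C7 bond of ring B is cut. This removes one ring and converts three ring stereocentres (C5, C6, C9) into epimerisable or as yet unformed centres of a monocyclic keto aldehyde, leaving only quaternary C10 to be made selectively. The forward step must be reversible yet stop at the ketol.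

13 to 12 to 10: the oxidation level at C6 and C8 is adjusted and the C5–H bond is traced to hydroboration of an exocyclic alkene. The demand is chemoselectivity against the silylated alkyne and, ideally, delivery of hydrogen to C5 on the face that gives the trans ring fusion.

10 to 8: the C7–C8 bond is cut, so the methyl ketone comes from a carboxylic acid and a methyl nucleophile. The demand is that addition stops at the ketone.

8 to 6: the C9–C10 bond is cut as a [3,3] retron, revealing an allyl ester whose rearrangement creates quaternary C10 and the exocyclic alkene in one step. The demand is absolute control at C10 by a chiral enolate controller.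

6 to 2 and 5, then 2 to 1 and 5 to 3: the ester C–O bond and one C–Si bond are cut, leading to two cheap achiral starting materials.

## Other disconnections considered

Alternative 1: Rings A and B are both opened by cutting C5–C10 and C8–C9 in a retro-Diels–Alder sense. In the forward direction the trienyl imide A1, activated by Me2AlCl, would cyclise through its 2-silyloxydiene (C5=C6–C7=C8) and its enoyl unit (C9=C10) to the trans-fused adduct A2. In its favour, two rings, two C–C bonds and four stereocentres (C5, C8, C9, C10) come from one step; the auxiliary is cheap and recoverable; and C6 appears as a silyl enol ether, a latent C6 oxygen. Against it here, the dienophile is β,β-disubstituted and must form quaternary C10, the diene terminus C5 is neopentylic, and the Lewis acid needed may cleave the enol ether. C8 emerges as CH–CH3 with no handle for the tertiary 8α-hydroxyl, the C6 ketone would still have to be reduced to the equatorial alcohol, and the C11 acyl group must be extended by three carbons. Compared with the chosen plan, A2 is richer in carbon stereocentres but poorer in the oxygen pattern, whereas 14 keeps a C8 ketone ready for C17. The cycloaddition is kinetically controlled and cannot correct itself, whereas the aldol is self-correcting. On ring construction alone the alternative is shorter, and in setting C10 with an auxiliary instead of a stoichiometric chiral boron reagent it is the better of the two. The downstream corrections would make the whole route longer.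

Alternative 2: The C13–CH3 and C14–C15 bonds are cut. In the forward direction AlMe3 with catalytic Cp2ZrCl2 would add methyl and aluminium syn across the alkyne of 20, and the alkenylalane (or its zinc derivative) would add to aldehyde 28 under chelation to give A3, which is identical with 31. In its favour, it is the most convergent union possible: one flask forms two C–C bonds, the E alkene and C15. Against it as the strategy-carrying step, it leaves the five ring stereocentres without a plan. Dimethylalkenylalanes are weak chelators, so the Felkin pathway could compete, and excess AlMe3 can methylate the aldehyde. Compared with the chosen plan, the product and the chelate model are the same; the chosen route forms the same bonds in steps 15 and 21 through an iodide and a magnesium reagent, where chelation is better established. The stereochemical logic at C15 is equal in both. The alternative is better by one step at this junction, and the chosen plan is stronger on the decalin.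

Alternative 3: The C4–C5 and C9–C10 bonds are cut in a polyene-cyclisation sense. In the forward direction MeAlCl2 or SnCl4 would open the (S)-epoxide of A4, the central E alkene would add through C5 to C4, and the β-keto ester enol would add through C9 to C10, giving the trans-decalin β-keto ester A5. In its favour, the precursor is acyclic and its single stereocentre comes from catalytic asymmetric oxidation; two rings and two bonds form at once with the ring fusion fixed by the alkene geometry; and the C8 ketone and C9 ester are useful handles. Against it here, A5 carries a 3β-hydroxyl that the target lacks and has no oxygen at C6, so one oxygen must be removed and another introduced at an unactivated methylene. The ester carbon must also be converted into the C11–C12–alkyne chain next to an epimerisable C9. Compared with the chosen plan, the oxygen pattern is wrong where the aldol places the C6 oxygen by construction, and the cationic cascade is kinetically controlled. It is the better plan in bonds formed per step and in its catalytic asymmetric entry, and the equal of the chosen plan in delivering a C8 ketone for C17. The corrective steps make it longer overall.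

Key step: step 8

Assumption: the (R,R)-diazaborolidine controller of step 4 is taken, by analogy with simple allyl esters, to expose the ketene acetal face that leads to (R)-C10 in 8; if a first run shows the opposite sense, the (S,S)-controller is used instead.

## Steps

Step 1
Reactants: 1 β-cyclocitral
Product: 2 β-cyclogeraniol
Conditions: NaBH4, MeOH, 0 °C
Reagents that add atoms: none
Why: 1,2-Reduction of the enal by borohydride; the β-carbon is tetrasubstituted, so conjugate reduction does not compete, and no stereocentre is formed.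

Step 2
Reactants: 3 hex-5-ynoic acid
Product: 5 6-[tri(propan-2-yl)silyl]hex-5-ynoic acid, via dilithium salt 4 (not isolated)
Conditions: n-BuLi (2.2 equiv), THF, −78 → 0 °C; i-Pr3SiCl, −78 °C → rt; aq. HCl
Reagents that add atoms: chlorotri(propan-2-yl)silane, CC(C)[Si](Cl)(C(C)C)C(C)C
Why: Double deprotonation (acid, then alkyne) and C-silylation of the acetylide; any silyl ester is hydrolysed on acidic work-up. The bulky silyl group shields the alkyne from MeLi in step 5 and from borane in step 6.

Step 3
Reactants: 2 β-cyclogeraniol; 5 6-[tri(propan-2-yl)silyl]hex-5-ynoic acid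
Product: 6 (2,6,6-trimethylcyclohex-1-en-1-yl)methyl 6-[tri(propan-2-yl)silyl]hex-5-ynoate
Conditions: DCC, DMAP (cat.), CH2Cl2, 0 °C → rt
Reagents that add atoms: none
Why: Steglich esterification (carbodiimide activation, acyl transfer through DMAP) joins the two achiral pieces under neutral conditions.

Step 4
Reactants: 6 (2,6,6-trimethylcyclohex-1-en-1-yl)methyl 6-[tri(propan-2-yl)silyl]hex-5-ynoate
Product: 8 (2R)-2-[(1R)-1,3,3-trimethyl-2-methylidenecyclohexyl]-6-[tri(propan-2-yl)silyl]hex-5-ynoic acid, via boron ketene acetal 7 (not isolated)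
Conditions: (4R,5R)-2-bromo-1,3-bis{[3,5-bis(trifluoromethyl)phenyl]sulfonyl}-4,5-diphenyl-1,3,2-diazaborolidine (made in the flask from the (R,R)-bis-sulfonamide and BBr3), i-Pr2NEt, CH2Cl2, −78 °C, then 4 °C → rt; aqueous work-up
Reagents that add atoms: none
Why: Enantioselective Ireland–Claisen rearrangement through a chiral boron ketene acetal: soft enolisation, then a [3,3] shift through a chair (a boat would clash the bulky O–B group with the ring carbon on the central allyl atom). The controller exposes one face of the ketene acetal, which fixes quaternary C10 whatever the enolate geometry and forms the C9–C10 bond; the geometry favoured by this amine and solvent (side chain trans to the allyloxy oxygen) should place C9 in its final sense.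

Step 5
Reactants: 8 (2R)-2-[(1R)-1,3,3-trimethyl-2-methylidenecyclohexyl]-6-[tri(propan-2-yl)silyl]hex-5-ynoic acid
Product: 10 (3R)-3-[(1R)-1,3,3-trimethyl-2-methylidenecyclohexyl]-7-[tri(propan-2-yl)silyl]hept-6-yn-2-one, via dilithium gem-diolate 9 (not isolated)
Conditions: MeLi (3 equiv), Et2O, 0 °C → rt; inverse quench into cold aq. HCl
Reagents that add atoms: methyllithium, [Li]C
Why: Ketone synthesis from a carboxylic acid and an organolithium: the dilithium gem-diolate does not add a second MeLi and collapses to the methyl ketone on quench. The silylalkyne is inert, and partial epimerisation at C9 would be corrected in step 8.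

Step 6
Reactants: 10 (3R)-3-[(1R)-1,3,3-trimethyl-2-methylidenecyclohexyl]-7-[tri(propan-2-yl)silyl]hept-6-yn-2-one
Product: 12 (2RS,3R)-3-[(1S,2S)-2-(hydroxymethyl)-1,3,3-trimethylcyclohexyl]-7-[tri(propan-2-yl)silyl]hept-6-yn-2-ol, via alkylborane 11 (not isolated)
Conditions: BH3·THF (excess), THF, 0 °C → rt; then NaOH, H2O2, 0 °C → rt
Reagents that add atoms: hydrogen peroxide, OO
Why: Hydroboration–oxidation puts boron on the terminal carbon of the 1,1-disubstituted alkene; in the chair with the C10 methyl axial, attack anti to the two flanking axial methyls (on C10 and C4) should deliver H to C5 trans to the C10 methyl, as the trans-decalin requires. Borane also reduces the ketone (both carbinol epimers are re-oxidised in step 7), and the silyl group is expected to slow attack on the alkyne.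

Step 7
Reactants: 12 (2RS,3R)-3-[(1S,2S)-2-(hydroxymethyl)-1,3,3-trimethylcyclohexyl]-7-[tri(propan-2-yl)silyl]hept-6-yn-2-ol
Product: 13 (1S,2S)-2,6,6-trimethyl-2-{(3R)-2-oxo-7-[tri(propan-2-yl)silyl]hept-6-yn-3-yl}cyclohexane-1-carbaldehyde
Conditions: Dess–Martin periodinane (3 equiv), NaHCO3, CH2Cl2, 0 °C → rt; buffered work-up, used crude
Reagents that add atoms: none
Why: Dess–Martin oxidation of the primary and the secondary alcohol in one operation, with no amine base, so the 1,5-keto aldehyde should reach the key step without uncontrolled aldol reaction or loss of water.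

Step 8
Reactants: 13 (1S,2S)-2,6,6-trimethyl-2-{(3R)-2-oxo-7-[tri(propan-2-yl)silyl]hept-6-yn-3-yl}cyclohexane-1-carbaldehyde
Product: 14 6α-hydroxy-14-[tri(propan-2-yl)silyl]-15,16,17-trinorlabd-13-yn-8-one, that is (1R,4S,4aS,8aS)-4-hydroxy-5,5,8a-trimethyl-1-{4-[tri(propan-2-yl)silyl]but-3-yn-1-yl}octahydronaphthalen-2(1H)-one
Conditions: K2CO3 (0.3 equiv), MeOH, 0 °C → rt; pH 7 buffer quench
Reagents that add atoms: none
Why: Carbonate in methanol reversibly forms the enolate of the methyl ketone at C7, which adds to the C6 aldehyde; this is an intramolecular aldol (ketol) addition under thermodynamic control, the closest known type being the base-mediated cyclisation of keto aldehydes with epimerisable α-centres. Ring B closes in a 6-(enolendo)-exo-trig mode, because the enolate C7=C8 bond lies inside the new ring and the aldehyde C=O outside it; the other enolate, at C9, could only close a cyclobutanol and is unproductive. C6 is controlled by aldol and retro-aldol equilibration, which should favour the equatorial 6α-hydroxyl because a 6β group would be syn-axial to the methyls on C10 and C4. C5 should arrive largely correct from step 6; a cis-fused ketol from the minor epimer can reopen, and the free aldehyde can epimerise through its enolate toward the trans ring fusion. C9 should arrive largely correct from step 4 and is held equatorial (9β chain) by enolisation of the C8 ketone. Quaternary C10 with its axial methyl is the fixed reference for all three. The step must stop at the ketol: a weak base, low temperature, a protic solvent and a neutral quench keep E1cB loss of hydroxide slow, and the silylalkyne is a spectator.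

Step 9
Reactants: 14 6α-hydroxy-14-[tri(propan-2-yl)silyl]-15,16,17-trinorlabd-13-yn-8-one
Product: 15 6α-(triethylsilyloxy)-14-[tri(propan-2-yl)silyl]-15,16,17-trinorlabd-13-yn-8-one
Conditions: Et3SiOTf, 2,6-lutidine, CH2Cl2, −78 °C
Reagents that add atoms: triethylsilyl trifluoromethanesulfonate, CC[Si](CC)(CC)OS(=O)(=O)C(F)(F)F
Why: Silylation of the hindered equatorial hydroxyl by the silyl triflate at low temperature outruns enol silylation of the ketone; the ether blocks retro-aldol cleavage and β-elimination in the next steps.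

Step 10
Reactants: 15 6α-(triethylsilyloxy)-14-[tri(propan-2-yl)silyl]-15,16,17-trinorlabd-13-yn-8-one
Product: 16 6α-(triethylsilyloxy)-14-[tri(propan-2-yl)silyl]-15,16-dinorlabd-8(17)-en-13-yne
Conditions: Tebbe reagent Cp2Ti(μ-CH2)(μ-Cl)AlMe2, pyridine, THF–toluene, −40 °C → rt
Reagents that add atoms: Tebbe reagent Cp2Ti(μ-CH2)(μ-Cl)AlMe2, C[Al-]1(C)C[Ti]([Cl+]1)(C1C=CC=C1)C1C=CC=C1
Why: Tebbe methylenation (titanium methylidene, [2+2] addition and cycloreversion) converts the enolisable β-silyloxy ketone to the exocyclic alkene without base, so C9 and the C6 ether are not disturbed.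

Step 11
Reactants: 16 6α-(triethylsilyloxy)-14-[tri(propan-2-yl)silyl]-15,16-dinorlabd-8(17)-en-13-yne
Product: 17 8α,17-epoxy-6α-(triethylsilyloxy)-14-[tri(propan-2-yl)silyl]-15,16-dinorlabd-13-yne
Conditions: mCPBA, NaHCO3, CH2Cl2, 0 °C
Reagents that add atoms: 3-chloroperoxybenzoic acid, OOC(=O)c1cccc(Cl)c1
Why: Prilezhaev epoxidation of the only reactive alkene (the silylalkyne is inert); the β face of the exocyclic alkene is shielded by the axial C10 methyl, which is 1,3 to C8, so the peracid should approach from the α face, as is usual for labd-8(17)-enes, placing the oxygen α.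

Step 12
Reactants: 17 8α,17-epoxy-6α-(triethylsilyloxy)-14-[tri(propan-2-yl)silyl]-15,16-dinorlabd-13-yne
Product: 18 6α-(triethylsilyloxy)-14-[tri(propan-2-yl)silyl]-15,16-dinorlabd-13-yn-8α-ol
Conditions: LiEt3BH, THF, 0 °C → rt
Reagents that add atoms: none
Why: Hydride opens the 2,2-disubstituted oxirane at its CH2 carbon (SN2) and leaves the C8–O bond intact, so the 8α-hydroxyl and the 8β-methyl (C17) follow from the face selectivity of step 11.

Step 13
Reactants: 18 6α-(triethylsilyloxy)-14-[tri(propan-2-yl)silyl]-15,16-dinorlabd-13-yn-8α-ol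
Product: 19 15,16-dinorlabd-13-yne-6α,8α-diol
Conditions: Bu4NF, THF, rt
Reagents that add atoms: none
Why: Fluoride cleaves the C(sp)–Si bond and the C6 silyl ether in the same operation, so no selectivity between the two silicon groups is asked for; both hydroxyls are re-protected together in step 14.

Step 14
Reactants: 19 15,16-dinorlabd-13-yne-6α,8α-diol
Product: 20 6α,8α-bis(triethylsilyloxy)-15,16-dinorlabd-13-yne
Conditions: Et3SiOTf (3 equiv), 2,6-lutidine, CH2Cl2, 0 °C → rt
Reagents that add atoms: triethylsilyl trifluoromethanesulfonate, CC[Si](CC)(CC)OS(=O)(=O)C(F)(F)F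
Why: The silyl triflate silylates the secondary and the tertiary hydroxyl and so removes the acidic protons before the organometallic steps; the terminal alkyne is untouched under amine-buffered conditions.

Step 15
Reactants: 20 6α,8α-bis(triethylsilyloxy)-15,16-dinorlabd-13-yne
Product: 22 (13E)-14-iodo-6α,8α-bis(triethylsilyloxy)-15-norlabd-13-ene, via alkenylalane 21 (not isolated)
Conditions: AlMe3, Cp2ZrCl2 (0.3 equiv), CH2Cl2, 0 °C → rt; then I2, THF, −30 → 0 °C
Reagents that add atoms: trimethylalane, C[Al](C)C; iodine, II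
Why: Negishi zirconium-catalysed methylalumination adds CH3 and Al syn across the terminal alkyne with CH3 on internal C13; iodinolysis of the C–Al bond with retention gives the (E)-iodoalkene, fixing the alkene geometry.

Step 16
Reactants: 23 3-methylbut-2-en-1-ol
Product: 24 [(2R)-3,3-dimethyloxiran-2-yl]methanol
Conditions: Ti(OiPr)4 (cat.), D-(−)-diethyl tartrate (cat.), t-BuOOH, 4 Å sieves, CH2Cl2, −20 °C
Reagents that add atoms: tert-butyl hydroperoxide, CC(C)(C)OO
Why: Sharpless asymmetric epoxidation of a primary allylic alcohol; with the D-(−)-tartrate the oxygen is delivered to the face that gives the (2R)-epoxy alcohol, the source of C5′.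

Step 17
Reactants: 24 [(2R)-3,3-dimethyloxiran-2-yl]methanol
Product: 25 (2S)-3-methylbut-3-ene-1,2-diol
Conditions: Ti(OiPr)4 (1.2 equiv), CH2Cl2, rt
Reagents that add atoms: none
Why: Hydroxyl-directed, titanium alkoxide-mediated isomerisation of a 2,3-epoxy alcohol with a fully substituted C3: the C3–O bond ionises and a methyl proton is lost, giving the 3-ene-1,2-diol. The C2–O bond is not broken, so the centre is retained and only its descriptor changes.

Step 18
Reactants: 25 (2S)-3-methylbut-3-ene-1,2-diol
Product: 26 (4S)-2-(4-methoxyphenyl)-4-(prop-1-en-2-yl)-1,3-dioxolane (both epimers at C2)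
Conditions: 4-MeOC6H4CH(OMe)2, PPTS (cat.), CH2Cl2, rt
Reagents that add atoms: 1-(dimethoxymethyl)-4-methoxybenzene, COc1ccc(C(OC)OC)cc1
Why: Acid-catalysed transacetalisation to the five-membered benzylidene-type acetal; the acetal centre is lost again in step 19.

Step 19
Reactants: 26 (4S)-2-(4-methoxyphenyl)-4-(prop-1-en-2-yl)-1,3-dioxolane
Product: 27 (2S)-2-[(4-methoxyphenyl)methoxy]-3-methylbut-3-en-1-ol
Conditions: i-Bu2AlH, CH2Cl2, −78 → 0 °C
Reagents that add atoms: none
Why: Regioselective reductive opening of the p-methoxybenzylidene acetal: aluminium binds the less hindered primary oxygen, that C–O bond breaks and hydride reduces the oxocarbenium ion, leaving the PMB ether on the secondary oxygen.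

Step 20
Reactants: 27 (2S)-2-[(4-methoxyphenyl)methoxy]-3-methylbut-3-en-1-ol
Product: 28 (2S)-2-[(4-methoxyphenyl)methoxy]-3-methylbut-3-enal
Conditions: Dess–Martin periodinane, NaHCO3, CH2Cl2, 0 °C; used at once
Reagents that add atoms: none
Why: Buffered Dess–Martin oxidation gives the α-alkoxy β,γ-unsaturated aldehyde without base, which limits epimerisation and migration of the alkene into conjugation.

Step 21
Reactants: 22 (13E)-14-iodo-6α,8α-bis(triethylsilyloxy)-15-norlabd-13-ene; 28 (2S)-2-[(4-methoxyphenyl)methoxy]-3-methylbut-3-enal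
Product: 31 (13E,15S)-15-{(1S)-1-[(4-methoxyphenyl)methoxy]-2-methylprop-2-en-1-yl}-6α,8α-bis(triethylsilyloxy)labd-13-en-15-ol, via alkenyllithium 29 (not isolated), via alkenylmagnesium bromide 30 (not isolated)
Conditions: t-BuLi (2.1 equiv), Et2O, −78 °C; MgBr2·OEt2; then 28 premixed with MgBr2·OEt2 in CH2Cl2, −78 °C; aq. NH4Cl
Reagents that add atoms: none
Why: Iodine–lithium exchange with retention of alkene geometry, transmetalation to magnesium, and Cram-chelate addition to the α-alkoxy aldehyde. Magnesium bridges the carbonyl and the PMB ether oxygen, and the alkenyl group should add to the face opposite the isopropenyl group, giving the syn (threo) 15S alcohol next to the 5′S centre.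

Step 22
Reactants: 31 (13E,15S)-15-{(1S)-1-[(4-methoxyphenyl)methoxy]-2-methylprop-2-en-1-yl}-6α,8α-bis(triethylsilyloxy)labd-13-en-15-ol
Product: 32 (13E,15S)-15-{(1S)-1-[(4-methoxyphenyl)methoxy]-2-methylprop-2-en-1-yl}-6α,8α,15-tris(triethylsilyloxy)labd-13-ene
Conditions: Et3SiCl, imidazole, DMF, 0 °C → rt
Reagents that add atoms: chlorotriethylsilane, CC[Si](Cl)(CC)CC
Why: Silylation of the secondary allylic hydroxyl, so that the lactone can later be built on the neighbouring oxygen only.

Step 23
Reactants: 32 (13E,15S)-15-{(1S)-1-[(4-methoxyphenyl)methoxy]-2-methylprop-2-en-1-yl}-6α,8α,15-tris(triethylsilyloxy)labd-13-ene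
Product: 33 (1S)-2-methyl-1-[(13E,15S)-6α,8α,15-tris(triethylsilyloxy)labd-13-en-15-yl]prop-2-en-1-ol
Conditions: DDQ, CH2Cl2–pH 7 buffer, 0 °C
Reagents that add atoms: none
Why: Oxidative cleavage of the PMB ether (hydride abstraction from the electron-rich benzylic position, then hydrolysis) frees the C5′ hydroxyl; under buffered conditions the silyl ethers and the isolated alkenes should not be attacked.

Step 24
Reactants: 33 (1S)-2-methyl-1-[(13E,15S)-6α,8α,15-tris(triethylsilyloxy)labd-13-en-15-yl]prop-2-en-1-ol
Product: 34 (1S)-2-methyl-1-[(13E,15S)-6α,8α,15-tris(triethylsilyloxy)labd-13-en-15-yl]prop-2-en-1-yl prop-2-enoate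
Conditions: CH2=CHCOCl, i-Pr2NEt, CH2Cl2, −78 → 0 °C
Reagents that add atoms: prop-2-enoyl chloride, C=CC(Cl)=O
Why: Acylation of the single free hydroxyl; a hindered amine and low temperature suppress conjugate addition to the acrylate.

Step 25
Reactants: 34 (1S)-2-methyl-1-[(13E,15S)-6α,8α,15-tris(triethylsilyloxy)labd-13-en-15-yl]prop-2-en-1-yl prop-2-enoate
Product: 35 (5S)-4-methyl-5-[(13E,15S)-6α,8α,15-tris(triethylsilyloxy)labd-13-en-15-yl]furan-2(5H)-one
Conditions: second-generation Grubbs catalyst (H2IMes)(PCy3)Cl2Ru=CHPh (10 mol%), toluene, 80 °C, high dilution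
Reagents that add atoms: none
Why: Ring-closing metathesis between the acrylate and the 1,1-disubstituted alkene closes the five-membered unsaturated lactone with loss of ethene; the trisubstituted C13=C14 alkene, shielded by the silyloxy group on C15, should be far less reactive, and C5′ is not touched.

Step 26
Reactants: 35 (5S)-4-methyl-5-[(13E,15S)-6α,8α,15-tris(triethylsilyloxy)labd-13-en-15-yl]furan-2(5H)-one
Product: 36 (5S)-5-{(1S,2E)-5-[(1R,2R,4S,4aS,8aS)-2,4-dihydroxy-2,5,5,8a-tetramethyldecahydronaphthalen-1-yl]-1-hydroxy-3-methylpent-2-en-1-yl}-4-methylfuran-2(5H)-one (target)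
Conditions: HF·pyridine, pyridine, THF, 0 °C → rt
Reagents that add atoms: none
Why: Buffered fluoride under mildly acidic, non-basic conditions removes the three triethylsilyl ethers while sparing the butenolide (no deprotonation at C5′) and the allylic C15 alcohol.

## Compound list

1 | β-cyclocitral (2,6,6-trimethylcyclohex-1-ene-1-carbaldehyde) | CC1=C(C=O)C(C)(C)CCC1 | starting material
2 | β-cyclogeraniol [(2,6,6-trimethylcyclohex-1-en-1-yl)methanol] | CC1=C(CO)C(C)(C)CCC1 | intermediate
3 | hex-5-ynoic acid | C#CCCCC(=O)O | starting material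
4 | dilithium salt of hex-5-ynoic acid (carboxylate and acetylide) | [Li+].[Li+].[C-]#CCCCC(=O)[O-] | intermediate
5 | 6-[tri(propan-2-yl)silyl]hex-5-ynoic acid | CC(C)[Si](C(C)C)(C(C)C)C#CCCCC(=O)O | intermediate
6 | (2,6,6-trimethylcyclohex-1-en-1-yl)methyl 6-[tri(propan-2-yl)silyl]hex-5-ynoate | CC1=C(COC(=O)CCCC#C[Si](C(C)C)(C(C)C)C(C)C)C(C)(C)CCC1 | intermediate
7 | boron ketene acetal of 6 (O-bound (4R,5R)-1,3-bis{[3,5-bis(trifluoromethyl)phenyl]sulfonyl}-4,5-diphenyl-1,3,2-diazaborolidin-2-yl; side chain trans to the allyloxy oxygen) | CC1=C(CO/C(OB2N(S(=O)(=O)c3cc(C(F)(F)F)cc(C(F)(F)F)c3)[C@H](c3ccccc3)[C@@H](c3ccccc3)N2S(=O)(=O)c3cc(C(F)(F)F)cc(C(F)(F)F)c3)=C/CCC#C[Si](C(C)C)(C(C)C)C(C)C)C(C)(C)CCC1 | intermediate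
8 | (2R)-2-[(1R)-1,3,3-trimethyl-2-methylidenecyclohexyl]-6-[tri(propan-2-yl)silyl]hex-5-ynoic acid | OC(=O)[C@H](CCC#C[Si](C(C)C)(C(C)C)C(C)C)[C@@]1(C)CCCC(C)(C)C1=C | intermediate
9 | dilithium (3R)-3-[(1R)-1,3,3-trimethyl-2-methylidenecyclohexyl]-7-[tri(propan-2-yl)silyl]hept-6-yne-2,2-diolate | [Li+].[Li+].CC([O-])([O-])[C@H](CCC#C[Si](C(C)C)(C(C)C)C(C)C)[C@@]1(C)CCCC(C)(C)C1=C | intermediate
10 | (3R)-3-[(1R)-1,3,3-trimethyl-2-methylidenecyclohexyl]-7-[tri(propan-2-yl)silyl]hept-6-yn-2-one | CC(=O)[C@H](CCC#C[Si](C(C)C)(C(C)C)C(C)C)[C@@]1(C)CCCC(C)(C)C1=C | intermediate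
11 | alkylborane from 10 (BH2 on the new CH2 at C6; the reduced C8 oxygen as its borane ester) | CC(O[BH2])[C@H](CCC#C[Si](C(C)C)(C(C)C)C(C)C)[C@@]1(C)CCCC(C)(C)[C@@H]1C[BH2] | intermediate
12 | (2RS,3R)-3-[(1S,2S)-2-(hydroxymethyl)-1,3,3-trimethylcyclohexyl]-7-[tri(propan-2-yl)silyl]hept-6-yn-2-ol | CC(O)[C@H](CCC#C[Si](C(C)C)(C(C)C)C(C)C)[C@@]1(C)CCCC(C)(C)[C@@H]1CO | intermediate
13 | (1S,2S)-2,6,6-trimethyl-2-{(3R)-2-oxo-7-[tri(propan-2-yl)silyl]hept-6-yn-3-yl}cyclohexane-1-carbaldehyde | CC(=O)[C@H](CCC#C[Si](C(C)C)(C(C)C)C(C)C)[C@@]1(C)CCCC(C)(C)[C@@H]1C=O | intermediate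
14 | 6α-hydroxy-14-[tri(propan-2-yl)silyl]-15,16,17-trinorlabd-13-yn-8-one | CC(C)[Si](C(C)C)(C(C)C)C#CCC[C@@H]1[C@@]2(C)CCCC(C)(C)[C@@H]2[C@@H](O)CC1=O | intermediate
15 | 6α-(triethylsilyloxy)-14-[tri(propan-2-yl)silyl]-15,16,17-trinorlabd-13-yn-8-one | CC(C)[Si](C(C)C)(C(C)C)C#CCC[C@@H]1[C@@]2(C)CCCC(C)(C)[C@@H]2[C@@H](O[Si](CC)(CC)CC)CC1=O | intermediate
16 | 6α-(triethylsilyloxy)-14-[tri(propan-2-yl)silyl]-15,16-dinorlabd-8(17)-en-13-yne | CC(C)[Si](C(C)C)(C(C)C)C#CCC[C@@H]1[C@@]2(C)CCCC(C)(C)[C@@H]2[C@@H](O[Si](CC)(CC)CC)CC1=C | intermediate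
17 | 8α,17-epoxy-6α-(triethylsilyloxy)-14-[tri(propan-2-yl)silyl]-15,16-dinorlabd-13-yne | CC(C)[Si](C(C)C)(C(C)C)C#CCC[C@@H]1[C@@]2(C)CCCC(C)(C)[C@@H]2[C@@H](O[Si](CC)(CC)CC)C[C@@]1(C3)O3 | intermediate
18 | 6α-(triethylsilyloxy)-14-[tri(propan-2-yl)silyl]-15,16-dinorlabd-13-yn-8α-ol | CC(C)[Si](C(C)C)(C(C)C)C#CCC[C@@H]1[C@@]2(C)CCCC(C)(C)[C@@H]2[C@@H](O[Si](CC)(CC)CC)C[C@@]1(C)O | intermediate
19 | 15,16-dinorlabd-13-yne-6α,8α-diol | C#CCC[C@@H]1[C@@]2(C)CCCC(C)(C)[C@@H]2[C@@H](O)C[C@@]1(C)O | intermediate
20 | 6α,8α-bis(triethylsilyloxy)-15,16-dinorlabd-13-yne | C#CCC[C@@H]1[C@@]2(C)CCCC(C)(C)[C@@H]2[C@@H](O[Si](CC)(CC)CC)C[C@@]1(C)O[Si](CC)(CC)CC | intermediate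
21 | (13E)-14-(dimethylalumanyl)-6α,8α-bis(triethylsilyloxy)-15-norlabd-13-ene | C[Al](C)/C=C(\C)CC[C@@H]1[C@@]2(C)CCCC(C)(C)[C@@H]2[C@@H](O[Si](CC)(CC)CC)C[C@@]1(C)O[Si](CC)(CC)CC | intermediate
22 | (13E)-14-iodo-6α,8α-bis(triethylsilyloxy)-15-norlabd-13-ene | I/C=C(\C)CC[C@@H]1[C@@]2(C)CCCC(C)(C)[C@@H]2[C@@H](O[Si](CC)(CC)CC)C[C@@]1(C)O[Si](CC)(CC)CC | intermediate
23 | 3-methylbut-2-en-1-ol | CC(C)=CCO | starting material
24 | [(2R)-3,3-dimethyloxiran-2-yl]methanol | CC1(C)O[C@@H]1CO | intermediate
25 | (2S)-3-methylbut-3-ene-1,2-diol | C=C(C)[C@H](O)CO | intermediate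
26 | (4S)-2-(4-methoxyphenyl)-4-(prop-1-en-2-yl)-1,3-dioxolane (both epimers at C2) | C=C(C)[C@H]1COC(c2ccc(OC)cc2)O1 | intermediate
27 | (2S)-2-[(4-methoxyphenyl)methoxy]-3-methylbut-3-en-1-ol | C=C(C)[C@H](OCc1ccc(OC)cc1)CO | intermediate
28 | (2S)-2-[(4-methoxyphenyl)methoxy]-3-methylbut-3-enal | C=C(C)[C@H](OCc1ccc(OC)cc1)C=O | intermediate
29 | (13E)-14-lithio-6α,8α-bis(triethylsilyloxy)-15-norlabd-13-ene | [Li]/C=C(\C)CC[C@@H]1[C@@]2(C)CCCC(C)(C)[C@@H]2[C@@H](O[Si](CC)(CC)CC)C[C@@]1(C)O[Si](CC)(CC)CC | intermediate
30 | (13E)-14-(bromomagnesio)-6α,8α-bis(triethylsilyloxy)-15-norlabd-13-ene | Br[Mg]/C=C(\C)CC[C@@H]1[C@@]2(C)CCCC(C)(C)[C@@H]2[C@@H](O[Si](CC)(CC)CC)C[C@@]1(C)O[Si](CC)(CC)CC | intermediate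
31 | (13E,15S)-15-{(1S)-1-[(4-methoxyphenyl)methoxy]-2-methylprop-2-en-1-yl}-6α,8α-bis(triethylsilyloxy)labd-13-en-15-ol | C=C(C)[C@H](OCc1ccc(OC)cc1)[C@@H](O)/C=C(\C)CC[C@@H]1[C@@]2(C)CCCC(C)(C)[C@@H]2[C@@H](O[Si](CC)(CC)CC)C[C@@]1(C)O[Si](CC)(CC)CC | intermediate
32 | (13E,15S)-15-{(1S)-1-[(4-methoxyphenyl)methoxy]-2-methylprop-2-en-1-yl}-6α,8α,15-tris(triethylsilyloxy)labd-13-ene | C=C(C)[C@H](OCc1ccc(OC)cc1)[C@@H](O[Si](CC)(CC)CC)/C=C(\C)CC[C@@H]1[C@@]2(C)CCCC(C)(C)[C@@H]2[C@@H](O[Si](CC)(CC)CC)C[C@@]1(C)O[Si](CC)(CC)CC | intermediate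
33 | (1S)-2-methyl-1-[(13E,15S)-6α,8α,15-tris(triethylsilyloxy)labd-13-en-15-yl]prop-2-en-1-ol | C=C(C)[C@H](O)[C@@H](O[Si](CC)(CC)CC)/C=C(\C)CC[C@@H]1[C@@]2(C)CCCC(C)(C)[C@@H]2[C@@H](O[Si](CC)(CC)CC)C[C@@]1(C)O[Si](CC)(CC)CC | intermediate
34 | (1S)-2-methyl-1-[(13E,15S)-6α,8α,15-tris(triethylsilyloxy)labd-13-en-15-yl]prop-2-en-1-yl prop-2-enoate | C=CC(=O)O[C@@H](C(C)=C)[C@@H](O[Si](CC)(CC)CC)/C=C(\C)CC[C@@H]1[C@@]2(C)CCCC(C)(C)[C@@H]2[C@@H](O[Si](CC)(CC)CC)C[C@@]1(C)O[Si](CC)(CC)CC | intermediate
35 | (5S)-4-methyl-5-[(13E,15S)-6α,8α,15-tris(triethylsilyloxy)labd-13-en-15-yl]furan-2(5H)-one | CC1=CC(=O)O[C@@H]1[C@@H](O[Si](CC)(CC)CC)/C=C(\C)CC[C@@H]1[C@@]2(C)CCCC(C)(C)[C@@H]2[C@@H](O[Si](CC)(CC)CC)C[C@@]1(C)O[Si](CC)(CC)CC | intermediate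
36 | (5S)-5-{(1S,2E)-5-[(1R,2R,4S,4aS,8aS)-2,4-dihydroxy-2,5,5,8a-tetramethyldecahydronaphthalen-1-yl]-1-hydroxy-3-methylpent-2-en-1-yl}-4-methylfuran-2(5H)-one | CC1=CC(=O)O[C@@H]1[C@@H](O)/C=C(\C)CC[C@@H]1[C@@]2(C)CCCC(C)(C)[C@@H]2[C@@H](O)C[C@@]1(C)O | target

## Step count and least certain steps

Total: 26 steps. Longest linear sequence: 20 steps from 1 (steps 1, 3 to 15, 21 to 26); the branch from 23 adds 5 steps before the union in step 21, and step 2 is a one-step branch.

Step 8 (key step). The most likely failure is loss of water from the ketol under the equilibrating conditions (E1cB through the C7 enolate), or incomplete epimerisation of the hindered C5 and C9 centres so that cis-fused or 9-epi ketols persist. Fallback, from 13 back to 14: drive the condensation deliberately (pyrrolidine, AcOH, warm benzene) to 14-[tri(propan-2-yl)silyl]-15,16,17-trinorlabd-6-en-13-yn-8-one F1, in which C5 (through the dienolate) and C9 can both settle into the trans-fused, equatorial arrangement. Then carry out a copper-catalysed conjugate borylation (CuCl, NaOt-Bu, DPEphos, bis(pinacolato)diboron, MeOH, THF), which should add boron to C6 from the open α face and give the 6α-boryl ketone F2. Oxidation with NaBO3·4H2O, with retention, returns 14.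

Step 4. The most likely failure is poor discrimination between the two faces of the ketene acetal (or the opposite sense) on this hindered, tetrasubstituted allyl terminus, together with slow rearrangement at low temperature. Fallback, from 6 back to 8: run the rearrangement without asymmetric induction (LiN(i-Pr)2, THF–DMPU, Me3SiCl, −78 °C → rt) through the trimethylsilyl ketene acetal F3 to the racemic acid F4. Resolve this by crystallising its salt with the 1-phenylethanamine antipode that deposits 8 as the 1-phenylethanaminium salt F5, and liberate 8 with dilute acid.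

Step 6. The most likely failure is competing hydroboration of the silylated alkyne during the slow reaction of the hindered alkene, or delivery of hydrogen to the wrong face of C5. Fallback, from 10 directly to 13: epoxidise the exocyclic alkene (mCPBA, NaHCO3) to the spiro-epoxide F6. Rearrange it with a bulky aluminium Lewis acid, MeAl(OAr)2 with Ar = 4-bromo-2,6-di-tert-butylphenyl, in CH2Cl2 at −78 °C (Meinwald rearrangement by 1,2-hydride shift). This gives 13 without touching the ketone, and any C5 epimer converges in step 8.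

Step 21. The most likely failure is erosion of chelate control by a competing Felkin pathway, or base-induced epimerisation and alkene migration in the sensitive aldehyde. Fallback, from 22 and 28 back to 31: couple under non-basic Nozaki–Hiyama–Kishi conditions (CrCl2, catalytic NiCl2, DMF) to the mixture of C15 epimers F7. Oxidise this with Dess–Martin periodinane to the enone F8, and reduce with K[s-Bu3BH] in THF at −78 °C; Felkin–Anh 1,2-reduction next to the α-alkoxy centre should give the syn alcohol 31.

Step 25. The most likely failure is ring closure onto the C13=C14 alkene (a six-membered lactone with loss of the decalin), or stalling of the catalyst at the 1,1-disubstituted alkene. Fallback, from 22 to 36: exchange iodine for lithium (t-BuLi) and formylate with DMF to the (13E)-enal F9. Carry out a vinylogous Mukaiyama aldol addition of 4-methyl-2-(trimethylsilyloxy)furan (BF3·OEt2, CH2Cl2, −78 °C), which is expected to favour the threo adducts. The decalin cannot bias the face, so the (15S,5′S) butenolide F10 would have to be separated from its (15R,5′R) partner, which is the price of this shortcut. HF·pyridine then gives 36.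

## Further compounds

F1 | step 8 | 14-[tri(propan-2-yl)silyl]-15,16,17-trinorlabd-6-en-13-yn-8-one | CC(C)[Si](C(C)C)(C(C)C)C#CCC[C@@H]1[C@@]2(C)CCCC(C)(C)[C@@H]2C=CC1=O
F2 | step 8 | 6α-(4,4,5,5-tetramethyl-1,3,2-dioxaborolan-2-yl)-14-[tri(propan-2-yl)silyl]-15,16,17-trinorlabd-13-yn-8-one | CC(C)[Si](C(C)C)(C(C)C)C#CCC[C@@H]1[C@@]2(C)CCCC(C)(C)[C@@H]2[C@@H](B3OC(C)(C)C(C)(C)O3)CC1=O
F3 | step 4 | trimethylsilyl ketene acetal of 6 (side chain trans to the allyloxy oxygen) | CC1=C(CO/C(O[Si](C)(C)C)=C/CCC#C[Si](C(C)C)(C(C)C)C(C)C)C(C)(C)CCC1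
F4 | step 4 | racemic 2-(1,3,3-trimethyl-2-methylidenecyclohexyl)-6-[tri(propan-2-yl)silyl]hex-5-ynoic acid | OC(=O)C(CCC#C[Si](C(C)C)(C(C)C)C(C)C)C1(C)CCCC(C)(C)C1=C
F5 | step 4 | 1-phenylethanaminium salt of 8 (one enantiomer of the amine, its stereochemistry not shown) | CC([NH3+])c1ccccc1.[O-]C(=O)[C@H](CCC#C[Si](C(C)C)(C(C)C)C(C)C)[C@@]1(C)CCCC(C)(C)C1=C
F6 | step 6 | (3R)-3-[(4R)-4,8,8-trimethyl-1-oxaspiro[2.5]octan-4-yl]-7-[tri(propan-2-yl)silyl]hept-6-yn-2-one (spiro-epoxide of 10, both epimers at the spiro carbon) | CC(=O)[C@H](CCC#C[Si](C(C)C)(C(C)C)C(C)C)[C@@]1(C)CCCC(C)(C)C12CO2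
F7 | step 21 | C15 epimers of 31 | C=C(C)[C@H](OCc1ccc(OC)cc1)C(O)/C=C(\C)CC[C@@H]1[C@@]2(C)CCCC(C)(C)[C@@H]2[C@@H](O[Si](CC)(CC)CC)C[C@@]1(C)O[Si](CC)(CC)CC
F8 | step 21 | (13E)-15-{(1S)-1-[(4-methoxyphenyl)methoxy]-2-methylprop-2-en-1-yl}-6α,8α-bis(triethylsilyloxy)labd-13-en-15-one | C=C(C)[C@H](OCc1ccc(OC)cc1)C(=O)/C=C(\C)CC[C@@H]1[C@@]2(C)CCCC(C)(C)[C@@H]2[C@@H](O[Si](CC)(CC)CC)C[C@@]1(C)O[Si](CC)(CC)CC
F9 | step 25 | (13E)-6α,8α-bis(triethylsilyloxy)labd-13-en-15-al | O=C/C=C(\C)CC[C@@H]1[C@@]2(C)CCCC(C)(C)[C@@H]2[C@@H](O[Si](CC)(CC)CC)C[C@@]1(C)O[Si](CC)(CC)CC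
F10 | step 25 | (5S)-5-[(13E,15S)-15-hydroxy-6α,8α-bis(triethylsilyloxy)labd-13-en-15-yl]-4-methylfuran-2(5H)-one | CC1=CC(=O)O[C@@H]1[C@@H](O)/C=C(\C)CC[C@@H]1[C@@]2(C)CCCC(C)(C)[C@@H]2[C@@H](O[Si](CC)(CC)CC)C[C@@]1(C)O[Si](CC)(CC)CC
A1 | alternative 1 | (4S)-4-benzyl-3-[(2E,8Z,10E)-9-(tert-butyldimethylsilyloxy)-3,7,7-trimethyldodeca-2,8,10-trienoyl]oxazolidin-2-one | O=C(/C=C(\C)CCCC(C)(C)/C=C(O[Si](C)(C)C(C)(C)C)/C=C/C)N1C(=O)OC[C@@H]1Cc1ccccc1
A2 | alternative 1 | (4S)-4-benzyl-3-[6-(tert-butyldimethylsilyloxy)drim-6-en-11-oyl]oxazolidin-2-one (trans-fused) | O=C(N1C(=O)OC[C@@H]1Cc1ccccc1)[C@@H]2[C@@]3(C)CCCC(C)(C)[C@@H]3C(O[Si](C)(C)C(C)(C)C)=C[C@@H]2C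
A3 | alternative 2 | (13E,15S)-15-{(1S)-1-[(4-methoxyphenyl)methoxy]-2-methylprop-2-en-1-yl}-6α,8α-bis(triethylsilyloxy)labd-13-en-15-ol (identical with 31) | C=C(C)[C@H](OCc1ccc(OC)cc1)[C@@H](O)/C=C(\C)CC[C@@H]1[C@@]2(C)CCCC(C)(C)[C@@H]2[C@@H](O[Si](CC)(CC)CC)C[C@@]1(C)O[Si](CC)(CC)CC
A4 | alternative 3 | methyl (6E)-9-[(2S)-3,3-dimethyloxiran-2-yl]-7-methyl-3-oxonon-6-enoate | COC(=O)CC(=O)CC/C=C(\C)CC[C@@H]1OC1(C)C
A5 | alternative 3 | methyl 3β-hydroxy-8-oxo-12-nordriman-11-oate | COC(=O)[C@@H]1[C@@]2(C)CC[C@H](O)C(C)(C)[C@@H]2CCC1=O
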